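**Retrosynthetic overview**

1. Numbering: C1 quaternary methyl-bearing fusion carbon, C2/C3 ring CH2, C4 isopropyl carbinol, C5 fusion CH, C6 aroyloxy carbon, C7 CH2, C8 methyl-bearing alkene carbon, C9 alkene CH, C10 isovaleryloxy carbon; ring A is the seven-membered ring, ring B the five-membered ring. The strategy rests on C10 of ring A, an allylic carbinol held between quaternary C1 and the trisubstituted C8=C9 alkene, which is the adduct of a (Z)-alkenyl metal at C9 with a neopentyl aldehyde at C10.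
2. Ring A is opened at C9–C10 (intramolecular Nozaki–Hiyama–Kishi reaction of a (Z)-iodoalkenyl aldehyde); the C6 aroyl ester is installed before this step and the C10 isovalerate after it.
3. The C6–C9 chain comes from a C6 dithiane (acyl anion) and (Z)-3-iodo-2-methylallyl bromide (C6–C7 bond); the C6 carbinol comes from a ketone reduction directed by the C4 hydroxyl.
4. Ring B carries the three ring stereocentres: C1 by enolate methylation anti to the C5 substituent, C5 by C4-hydroxyl-directed hydrogenation of a C1=C5 alkene, the ring by Dieckmann closure (C1–C5), and C4 from (S)-2-hydroxy-3-methylbutanoic acid by alkylation with self-regeneration of the stereocentre.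
5. Order of ring formation: ring B (step 5), then ring A (step 24).

Key step: step 24

Remark (assumption): the hindered tertiary C4 hydroxyl is carried unprotected (it directs steps 9 and 18 and should not acylate under the conditions used), and the cyclisation substrate already carries the final C6 ester in silyl-protected form. Abbreviations: PMB = 4-methoxybenzyl, TBS = tert-butyldimethylsilyl, Tf = trifluoromethanesulfonyl.

**Route**

Step 1
Reactants: 1 (S)-2-hydroxy-3-methylbutanoic acid
Product: 2 (2S,5S)-2-tert-butyl-5-(propan-2-yl)-1,3-dioxolan-4-one (cis)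
Conditions: pivalaldehyde, p-TsOH (cat.), pentane, reflux, Dean–Stark; crystallisation
Reagents that add atoms: pivalaldehyde (2,2-dimethylpropanal), CC(C)(C)C=O
Why: Acid-catalysed acetalisation with removal of water gives the dioxolanone, whose cis isomer (tert-butyl and isopropyl on one face) is favoured and purified by crystallisation, so that the acetal carbon stores the chirality of the future C4.

Step 2
Reactants: 2 (2S,5S)-2-tert-butyl-5-(propan-2-yl)-1,3-dioxolan-4-one
Product: 4 (2S,5S)-2-tert-butyl-5-(prop-2-en-1-yl)-5-(propan-2-yl)-1,3-dioxolan-4-one, via lithium enolate 3 (not isolated)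
Conditions: LiN(iPr)2, THF, −78 °C; then allyl bromide, −78 to −30 °C
Reagents that add atoms: allyl bromide, C=CCBr
Why: Enolate alkylation with self-regeneration of the stereocentre: the planar enolate is allylated on the face opposite the tert-butyl group, so allyl replaces the former hydrogen with overall retention and fixes C4 as a quaternary carbinol carbon.

Step 3
Reactants: 4 (2S,5S)-5-allyl-2-tert-butyl-5-(propan-2-yl)-1,3-dioxolan-4-one
Product: 5 methyl (2E)-4-[(2S,4S)-2-tert-butyl-5-oxo-4-(propan-2-yl)-1,3-dioxolan-4-yl]but-2-enoate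
Conditions: methyl acrylate (5 equiv), Hoveyda–Grubbs second-generation catalyst (5 mol %), CH2Cl2, 40 °C
Reagents that add atoms: methyl acrylate, C=CC(=O)OC
Why: Olefin cross-metathesis between a terminal alkene and an acrylate is selective for the cross product as the (E)-enoate and brings in C1 and C10.

Step 4
Reactants: 5 methyl (2E)-4-[(2S,4S)-2-tert-butyl-5-oxo-4-(propan-2-yl)-1,3-dioxolan-4-yl]but-2-enoate
Product: 6 methyl 4-[(2S,4S)-2-tert-butyl-5-oxo-4-(propan-2-yl)-1,3-dioxolan-4-yl]butanoate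
Conditions: H2 (1 atm), Pd/C, EtOAc, rt
Reagents that add atoms: none
Why: Heterogeneous catalytic hydrogenation saturates the conjugated alkene and leaves the acetal lactone and the ester untouched.

Step 5
Reactants: 6 methyl 4-[(2S,4S)-2-tert-butyl-5-oxo-4-(propan-2-yl)-1,3-dioxolan-4-yl]butanoate
Product: 7 methyl (3S)-3-hydroxy-2-oxo-3-(propan-2-yl)cyclopentane-1-carboxylate (keto/enol forms and C1 epimers)
Conditions: LiN(SiMe3)2 (2.2 equiv), THF, −78 to 0 °C; then 1 M HCl
Reagents that add atoms: none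
Why: Dieckmann (intramolecular Claisen) condensation: the ester enolate at C1 acylates the dioxolanone carbonyl (C5) in a 5-exo-trig closure, the acetal alkoxide leaves as pivalaldehyde, the acidic β-keto ester drives the equilibrium, and only C1 can enolise because C4 is quaternary.

Step 6
Reactants: 7 methyl (3S)-3-hydroxy-2-oxo-3-(propan-2-yl)cyclopentane-1-carboxylate
Product: 8 methyl (3S)-3-hydroxy-3-(propan-2-yl)-2-[(trifluoromethanesulfonyl)oxy]cyclopent-1-ene-1-carboxylate
Conditions: NaH (1.05 equiv), PhNTf2 (1.1 equiv), THF, 0 °C to rt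
Reagents that add atoms: N-phenylbis(trifluoromethanesulfonimide), O=S(=O)(N(c1ccccc1)S(=O)(=O)C(F)(F)F)C(F)(F)F
Why: O-sulfonylation of the β-keto ester enolate gives the enol triflate regiospecifically across C5=C1, the far less acidic and hindered tertiary alcohol staying free.

Step 7
Reactants: 8 methyl (3S)-3-hydroxy-3-(propan-2-yl)-2-[(trifluoromethanesulfonyl)oxy]cyclopent-1-ene-1-carboxylate
Product: 9 methyl (3S)-2-formyl-3-hydroxy-3-(propan-2-yl)cyclopent-1-ene-1-carboxylate
Conditions: CO (1 atm), Pd(OAc)2 (5 mol %), dppp (5 mol %), Et3SiH (2 equiv), Et3N (2.5 equiv), DMF, 70 °C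
Reagents that add atoms: carbon monoxide, [C-]#[O+]
Why: Palladium-catalysed reductive carbonylation (formylation) of an enol triflate: oxidative addition to zerovalent palladium, CO insertion and hydride transfer from the silane place C6 on C5 as an aldehyde.

Step 8
Reactants: 9 methyl (3S)-2-formyl-3-hydroxy-3-(propan-2-yl)cyclopent-1-ene-1-carboxylate
Product: 10 methyl (3S)-2-(dimethoxymethyl)-3-hydroxy-3-(propan-2-yl)cyclopent-1-ene-1-carboxylate
Conditions: HC(OMe)3, MeOH, p-TsOH (cat.), rt
Reagents that add atoms: trimethyl orthoformate, COC(OC)OC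
Why: Acid-catalysed acetalisation masks the C6 aldehyde so that C5 cannot epimerise once the alkene is reduced; the allylic tertiary alcohol does not ionise because the alkene is electron-poor.

Step 9
Reactants: 10 methyl (3S)-2-(dimethoxymethyl)-3-hydroxy-3-(propan-2-yl)cyclopent-1-ene-1-carboxylate
Product: 11 methyl (1R,2R,3S)-2-(dimethoxymethyl)-3-hydroxy-3-(propan-2-yl)cyclopentane-1-carboxylate
Conditions: H2 (20 bar), [Ir(cod)(PCy3)(py)]PF6 (10 mol %), CH2Cl2, rt
Reagents that add atoms: none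
Why: Hydroxyl-directed homogeneous hydrogenation: the cationic iridium catalyst binds the C4 hydroxyl and delivers both hydrogens to the tetrasubstituted C1=C5 alkene from the hydroxyl face (also the face away from isopropyl), which sets H-5 cis to the C4 oxygen; the C1 centre formed here is erased in the next step.

Step 10
Reactants: 11 methyl (1R,2R,3S)-2-(dimethoxymethyl)-3-hydroxy-3-(propan-2-yl)cyclopentane-1-carboxylate
Product: 13 methyl (1R,2R,3S)-2-(dimethoxymethyl)-3-hydroxy-1-methyl-3-(propan-2-yl)cyclopentane-1-carboxylate, via dilithium alkoxide enolate 12 (not isolated)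
Conditions: LiN(iPr)2 (2.3 equiv), THF, −78 °C; then MeI, −78 to −30 °C; then H2O
Reagents that add atoms: iodomethane, CI
Why: Ester enolate alkylation: the C1 enolate is methylated on the face opposite the dimethoxymethyl group on C5, which creates the quaternary C1 with methyl cis to H-5 and to the C4 hydroxyl, while the hindered lithium alkoxide is not methylated at low temperature.

Step 11
Reactants: 13 methyl (1R,2R,3S)-2-(dimethoxymethyl)-3-hydroxy-1-methyl-3-(propan-2-yl)cyclopentane-1-carboxylate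
Product: 14 methyl (1R,2R,3S)-2-(1,3-dithian-2-yl)-3-hydroxy-1-methyl-3-(propan-2-yl)cyclopentane-1-carboxylate
Conditions: HS(CH2)3SH (1.5 equiv), BF3·OEt2 (1.2 equiv), CH2Cl2, −20 to 0 °C
Reagents that add atoms: propane-1,3-dithiol, SCCCS
Why: Lewis-acid-mediated transthioacetalisation turns the C6 acetal into the 1,3-dithiane needed for polarity reversal without passing through a free, epimerisable aldehyde.

Step 12
Reactants: 14 methyl (1R,2R,3S)-2-(1,3-dithian-2-yl)-3-hydroxy-1-methyl-3-(propan-2-yl)cyclopentane-1-carboxylate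
Product: 15 (1S,2R,3R)-2-(1,3-dithian-2-yl)-3-(hydroxymethyl)-3-methyl-1-(propan-2-yl)cyclopentan-1-ol
Conditions: LiAlH4, THF, 0 °C to rt
Reagents that add atoms: none
Why: Hydride reduction of the neopentyl methyl ester gives the C10 primary alcohol; the dithiane and the tertiary alcohol are inert.

Step 13
Reactants: 15 (1S,2R,3R)-2-(1,3-dithian-2-yl)-3-(hydroxymethyl)-3-methyl-1-(propan-2-yl)cyclopentan-1-ol
Product: 16 (1S,2R,3R)-2-(1,3-dithian-2-yl)-3-{[(4-methoxyphenyl)methoxy]methyl}-3-methyl-1-(propan-2-yl)cyclopentan-1-ol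
Conditions: NaH (1.1 equiv), PMBCl (1.1 equiv), Bu4NI (cat.), THF–DMF, 0 °C to rt
Reagents that add atoms: 4-methoxybenzyl chloride, COc1ccc(CCl)cc1
Why: Williamson etherification takes place at the primary C10 alkoxide much faster than at the tertiary C4 alcohol flanked by isopropyl, and the PMB ether survives the organolithium step that follows.

Step 14
Reactants: 17 prop-2-yn-1-ol
Product: 19 (2Z)-3-iodo-2-methylprop-2-en-1-ol, via alkenylmagnesium chelate 18 (not isolated)
Conditions: MeMgBr (3 equiv), CuI (10 mol %), THF, −10 °C to rt; then I2, −78 to 0 °C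
Reagents that add atoms: methylmagnesium bromide, C[Mg]Br; iodine, II
Why: Copper-catalysed anti-carbomagnesiation of the propargylic alkoxide gives a five-membered alkenylmagnesium chelate, and iodinolysis with retention fixes the (Z) geometry (iodine cis to CH2OH).

Step 15
Reactants: 19 (2Z)-3-iodo-2-methylprop-2-en-1-ol
Product: 20 (1Z)-3-bromo-1-iodo-2-methylprop-1-ene
Conditions: CBr4, PPh3, CH2Cl2, 0 °C
Reagents that add atoms: tetrabromomethane, BrC(Br)(Br)Br
Why: Appel bromination converts the allylic alcohol into the bromide under neutral conditions without touching the alkenyl iodide or its geometry.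

Step 16
Reactants: 16 (1S,2R,3R)-2-(1,3-dithian-2-yl)-3-{[(4-methoxyphenyl)methoxy]methyl}-3-methyl-1-(propan-2-yl)cyclopentan-1-ol; 20 (1Z)-3-bromo-1-iodo-2-methylprop-1-ene
Product: 22 (1S,2R,3R)-2-{2-[(2Z)-3-iodo-2-methylprop-2-en-1-yl]-1,3-dithian-2-yl}-3-{[(4-methoxyphenyl)methoxy]methyl}-3-methyl-1-(propan-2-yl)cyclopentan-1-ol, via dilithiated dithiane 21 (not isolated)
Conditions: t-BuLi (2.05 equiv), THF–HMPA (10:1), −78 °C; then 20, −78 to −40 °C; then H2O
Reagents that add atoms: none
Why: Corey–Seebach alkylation: the 2-lithio-1,3-dithiane (C6 acyl anion equivalent) displaces the allylic bromide in an SN2 reaction to form C6–C7, and the sulfur-stabilised anion has no driving force for iodine–lithium exchange with the alkenyl iodide.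

Step 17
Reactants: 22 (1S,2R,3R)-2-{2-[(2Z)-3-iodo-2-methylprop-2-en-1-yl]-1,3-dithian-2-yl}-3-{[(4-methoxyphenyl)methoxy]methyl}-3-methyl-1-(propan-2-yl)cyclopentan-1-ol
Product: 23 (3Z)-1-[(1R,2S,5R)-2-hydroxy-5-{[(4-methoxyphenyl)methoxy]methyl}-5-methyl-2-(propan-2-yl)cyclopentyl]-4-iodo-3-methylbut-3-en-1-one
Conditions: MeI (excess), CaCO3, MeCN–H2O (9:1), 45 °C
Reagents that add atoms: water, O
Why: S-Methylation of the dithiane and hydrolysis of the sulfonium salt under CaCO3 buffer unmask the C6 ketone near neutrality, which spares the alkenyl iodide, the PMB ether, the β,γ-position of the alkene and the configuration at C5.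

Step 18
Reactants: 23 (3Z)-1-[(1R,2S,5R)-2-hydroxy-5-{[(4-methoxyphenyl)methoxy]methyl}-5-methyl-2-(propan-2-yl)cyclopentyl]-4-iodo-3-methylbut-3-en-1-one
Product: 24 (1S,2S,3R)-2-[(1R,3Z)-1-hydroxy-4-iodo-3-methylbut-3-en-1-yl]-3-{[(4-methoxyphenyl)methoxy]methyl}-3-methyl-1-(propan-2-yl)cyclopentan-1-ol
Conditions: Me4NBH(OAc)3 (5 equiv), MeCN–AcOH (1:1), −30 to −20 °C
Reagents that add atoms: none
Why: Evans–Saksena reduction: the C4 hydroxyl exchanges onto boron and hydride is delivered intramolecularly through a chair transition state trans-fused to ring B, with the carbonyl oxygen axial and C7 equatorial (away from the axial isopropyl), which should give the (6R) carbinol.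

Step 19
Reactants: 25 4-hydroxybenzoic acid
Product: 27 4-[(tert-butyldimethylsilyl)oxy]benzoic acid, via bis-silylated ester 26 (not isolated)
Conditions: TBSCl (2.5 equiv), imidazole, DMF, rt; then THF–AcOH–H2O (3:1:1), rt
Reagents that add atoms: tert-butyldimethylsilyl chloride, CC(C)(C)[Si](C)(C)Cl
Why: Silylation of phenol and acid followed by selective hydrolysis of the labile silyl ester gives the O-silylated acid, the aryl silyl ether being stable to mild acid.

Step 20
Reactants: 27 4-[(tert-butyldimethylsilyl)oxy]benzoic acid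
Product: 28 4-[(tert-butyldimethylsilyl)oxy]benzoyl chloride
Conditions: (COCl)2, DMF (cat.), CH2Cl2, 0 °C to rt; evaporation
Reagents that add atoms: oxalyl chloride, ClC(=O)C(Cl)=O
Why: Acid chloride formation through the Vilsmeier-type chloroiminium activation works under neutral conditions that keep the aryl silyl ether.

Step 21
Reactants: 24 (1S,2S,3R)-2-[(1R,3Z)-1-hydroxy-4-iodo-3-methylbut-3-en-1-yl]-3-{[(4-methoxyphenyl)methoxy]methyl}-3-methyl-1-(propan-2-yl)cyclopentan-1-ol; 28 4-[(tert-butyldimethylsilyl)oxy]benzoyl chloride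
Product: 29 (1R,3Z)-1-[(1S,2S,5R)-2-hydroxy-5-{[(4-methoxyphenyl)methoxy]methyl}-5-methyl-2-(propan-2-yl)cyclopentyl]-4-iodo-3-methylbut-3-en-1-yl 4-[(tert-butyldimethylsilyl)oxy]benzoate
Conditions: Et3N, DMAP (0.5 equiv), CH2Cl2, rt to 40 °C
Reagents that add atoms: none
Why: DMAP-catalysed acylation (nucleophilic catalysis) esterifies the secondary C6 alcohol, the tertiary C4 alcohol being too hindered to react.

Step 22
Reactants: 29 the C6 aroyl ester, C10 PMB ether
Product: 30 (1R,3Z)-1-[(1S,2S,5R)-2-hydroxy-5-(hydroxymethyl)-5-methyl-2-(propan-2-yl)cyclopentyl]-4-iodo-3-methylbut-3-en-1-yl 4-[(tert-butyldimethylsilyl)oxy]benzoate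
Conditions: DDQ, CH2Cl2–pH 7 buffer (10:1), 0 °C
Reagents that add atoms: none
Why: Oxidative PMB cleavage (hydride abstraction by DDQ, hydrolysis of the oxocarbenium ion) frees the C10 alcohol without affecting the ester, the aryl silyl ether or the alkenyl iodide, and the neutral medium avoids acyl migration.

Step 23
Reactants: 30 the C10 primary alcohol
Product: 31 (1R,3Z)-1-[(1S,2S,5R)-5-formyl-2-hydroxy-5-methyl-2-(propan-2-yl)cyclopentyl]-4-iodo-3-methylbut-3-en-1-yl 4-[(tert-butyldimethylsilyl)oxy]benzoate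
Conditions: Dess–Martin periodinane, CH2Cl2, 0 °C to rt
Reagents that add atoms: none
Why: Dess–Martin oxidation converts the neopentyl primary alcohol into the non-enolisable C10 aldehyde under neutral conditions, and the tertiary alcohol cannot be oxidised.

Step 24
Reactants: 31 the (Z)-iodoalkenyl C10 aldehyde
Product: 33 (3S,3aS,4R,8S,8aR)-3,8-dihydroxy-6,8a-dimethyl-3-(propan-2-yl)-1,2,3,3a,4,5,8,8a-octahydroazulen-4-yl 4-[(tert-butyldimethylsilyl)oxy]benzoate, via alkenylchromium species 32 (not isolated)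
Conditions: CrCl2 (10 equiv), NiCl2 (0.2 equiv), degassed DMF, rt, 0.003 M, slow addition of 31
Reagents that add atoms: none
Why: Nozaki–Hiyama–Kishi reaction: zerovalent nickel, formed from NiCl2 by CrCl2, inserts into the C9–I bond, transmetalation to trivalent chromium gives the alkenylchromium species 32 with retention of the (Z) geometry, and 32 adds to the C10 aldehyde to form C9–C10. The closest known reaction type is the intramolecular Nozaki–Hiyama–Kishi cyclisation of iodoalkenyl aldehydes to cyclic allylic alcohols. Ring A closes in a 7-exo-trig mode at the aldehyde carbon; the (Z) alkene holds C7 and C9 on one side and supplies the turn, and the cis arrangement of C6 and C10 on ring B keeps the two ends close. The new stereocentre C10 is controlled by the forming ring: the chromium-bound carbonyl oxygen should point away from the C1 methyl toward the outside of the ring, which gives the (10S) alcohol trans to that methyl. The step needs selectivity for the aldehyde over the aryl ester and tolerance of the free tertiary alcohol, both normal for organochromium reagents, and ring closure over intermolecular coupling, secured by high dilution and by the non-enolisable aldehyde.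

Step 25
Reactants: 33 the bicyclic C10 allylic alcohol
Product: 34 (3S,3aS,4R,8S,8aR)-3-hydroxy-6,8a-dimethyl-8-[(3-methylbutanoyl)oxy]-3-(propan-2-yl)-1,2,3,3a,4,5,8,8a-octahydroazulen-4-yl 4-[(tert-butyldimethylsilyl)oxy]benzoate
Conditions: isovaleryl chloride (2 equiv), pyridine, DMAP (0.2 equiv), CH2Cl2, 0 °C to rt
Reagents that add atoms: isovaleryl chloride (3-methylbutanoyl chloride), CC(C)CC(Cl)=O
Why: DMAP-catalysed acylation esterifies the secondary allylic C10 alcohol, the tertiary C4 alcohol does not react, and the mild base leaves the C6 aroyl ester in place.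

Step 26
Reactants: 34 the silyl-protected diester
Product: 35 (3S,3aS,4R,8S,8aR)-3-hydroxy-6,8a-dimethyl-8-[(3-methylbutanoyl)oxy]-3-(propan-2-yl)-1,2,3,3a,4,5,8,8a-octahydroazulen-4-yl 4-hydroxybenzoate (CNP0086724.3)
Conditions: Bu4NF (1.2 equiv), AcOH (1.2 equiv), THF, 0 °C
Reagents that add atoms: none
Why: Fluoride-mediated desilylation cleaves the aryl silyl ether, and buffering with acetic acid keeps the phenoxide from attacking either ester.

**Compound list**

1 | (S)-2-hydroxy-3-methylbutanoic acid | CC(C)[C@H](O)C(=O)O | starting material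
2 | (2S,5S)-2-tert-butyl-5-(propan-2-yl)-1,3-dioxolan-4-one | CC(C)[C@@H]1O[C@H](C(C)(C)C)OC1=O | intermediate
3 | lithium enolate of 2 (not isolated) | CC(C)C1=C(O[Li])O[C@@H](C(C)(C)C)O1 | intermediate
4 | (2S,5S)-2-tert-butyl-5-(prop-2-en-1-yl)-5-(propan-2-yl)-1,3-dioxolan-4-one | CC(C)[C@]1(CC=C)O[C@H](C(C)(C)C)OC1=O | intermediate
5 | methyl (2E)-4-[(2S,4S)-2-tert-butyl-5-oxo-4-(propan-2-yl)-1,3-dioxolan-4-yl]but-2-enoate | CC(C)[C@]1(C/C=C/C(=O)OC)O[C@H](C(C)(C)C)OC1=O | intermediate
6 | methyl 4-[(2S,4S)-2-tert-butyl-5-oxo-4-(propan-2-yl)-1,3-dioxolan-4-yl]butanoate | CC(C)[C@]1(CCCC(=O)OC)O[C@H](C(C)(C)C)OC1=O | intermediate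
7 | methyl (3S)-3-hydroxy-2-oxo-3-(propan-2-yl)cyclopentane-1-carboxylate | COC(=O)C1CC[C@](O)(C(C)C)C1=O | intermediate
8 | methyl (3S)-3-hydroxy-3-(propan-2-yl)-2-[(trifluoromethanesulfonyl)oxy]cyclopent-1-ene-1-carboxylate | COC(=O)C1=C(OS(=O)(=O)C(F)(F)F)[C@@](O)(C(C)C)CC1 | intermediate
9 | methyl (3S)-2-formyl-3-hydroxy-3-(propan-2-yl)cyclopent-1-ene-1-carboxylate | COC(=O)C1=C(C=O)[C@@](O)(C(C)C)CC1 | intermediate
10 | methyl (3S)-2-(dimethoxymethyl)-3-hydroxy-3-(propan-2-yl)cyclopent-1-ene-1-carboxylate | COC(=O)C1=C(C(OC)OC)[C@@](O)(C(C)C)CC1 | intermediate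
11 | methyl (1R,2R,3S)-2-(dimethoxymethyl)-3-hydroxy-3-(propan-2-yl)cyclopentane-1-carboxylate | COC(=O)[C@@H]1CC[C@](O)(C(C)C)[C@@H]1C(OC)OC | intermediate
12 | dilithium alkoxide enolate of 11 (not isolated) | COC(O[Li])=C1CC[C@](O[Li])(C(C)C)[C@@H]1C(OC)OC | intermediate
13 | methyl (1R,2R,3S)-2-(dimethoxymethyl)-3-hydroxy-1-methyl-3-(propan-2-yl)cyclopentane-1-carboxylate | COC(=O)[C@]1(C)CC[C@](O)(C(C)C)[C@@H]1C(OC)OC | intermediate
14 | methyl (1R,2R,3S)-2-(1,3-dithian-2-yl)-3-hydroxy-1-methyl-3-(propan-2-yl)cyclopentane-1-carboxylate | COC(=O)[C@]1(C)CC[C@](O)(C(C)C)[C@@H]1C2SCCCS2 | intermediate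
15 | (1S,2R,3R)-2-(1,3-dithian-2-yl)-3-(hydroxymethyl)-3-methyl-1-(propan-2-yl)cyclopentan-1-ol | OC[C@]1(C)CC[C@](O)(C(C)C)[C@@H]1C2SCCCS2 | intermediate
16 | (1S,2R,3R)-2-(1,3-dithian-2-yl)-3-{[(4-methoxyphenyl)methoxy]methyl}-3-methyl-1-(propan-2-yl)cyclopentan-1-ol | COc1ccc(COC[C@]2(C)CC[C@](O)(C(C)C)[C@@H]2C3SCCCS3)cc1 | intermediate
17 | prop-2-yn-1-ol | C#CCO | starting material
18 | 4-methyl-2,5-dihydro-1,2-oxamagnesole, the chelated (Z)-alkenylmagnesium alkoxide (not isolated) | CC1=C[Mg]OC1 | intermediate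
19 | (2Z)-3-iodo-2-methylprop-2-en-1-ol | OC/C(C)=C\I | intermediate
20 | (1Z)-3-bromo-1-iodo-2-methylprop-1-ene | BrC/C(C)=C\I | intermediate
21 | dilithio derivative of 16: lithium alkoxide, 2-lithio-1,3-dithiane (not isolated) | COc1ccc(COC[C@]2(C)CC[C@](O[Li])(C(C)C)[C@@H]2C3([Li])SCCCS3)cc1 | intermediate
22 | (1S,2R,3R)-2-{2-[(2Z)-3-iodo-2-methylprop-2-en-1-yl]-1,3-dithian-2-yl}-3-{[(4-methoxyphenyl)methoxy]methyl}-3-methyl-1-(propan-2-yl)cyclopentan-1-ol | COc1ccc(COC[C@]2(C)CC[C@](O)(C(C)C)[C@@H]2C3(C/C(C)=C\I)SCCCS3)cc1 | intermediate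
23 | (3Z)-1-[(1R,2S,5R)-2-hydroxy-5-{[(4-methoxyphenyl)methoxy]methyl}-5-methyl-2-(propan-2-yl)cyclopentyl]-4-iodo-3-methylbut-3-en-1-one | COc1ccc(COC[C@]2(C)CC[C@](O)(C(C)C)[C@@H]2C(=O)C/C(C)=C\I)cc1 | intermediate
24 | (1S,2S,3R)-2-[(1R,3Z)-1-hydroxy-4-iodo-3-methylbut-3-en-1-yl]-3-{[(4-methoxyphenyl)methoxy]methyl}-3-methyl-1-(propan-2-yl)cyclopentan-1-ol | COc1ccc(COC[C@]2(C)CC[C@](O)(C(C)C)[C@@H]2[C@H](O)C/C(C)=C\I)cc1 | intermediate
25 | 4-hydroxybenzoic acid | O=C(O)c1ccc(O)cc1 | starting material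
26 | tert-butyldimethylsilyl 4-[(tert-butyldimethylsilyl)oxy]benzoate (not isolated) | CC(C)(C)[Si](C)(C)OC(=O)c1ccc(O[Si](C)(C)C(C)(C)C)cc1 | intermediate
27 | 4-[(tert-butyldimethylsilyl)oxy]benzoic acid | CC(C)(C)[Si](C)(C)Oc1ccc(C(=O)O)cc1 | intermediate
28 | 4-[(tert-butyldimethylsilyl)oxy]benzoyl chloride | CC(C)(C)[Si](C)(C)Oc1ccc(C(Cl)=O)cc1 | intermediate
29 | (1R,3Z)-1-[(1S,2S,5R)-2-hydroxy-5-{[(4-methoxyphenyl)methoxy]methyl}-5-methyl-2-(propan-2-yl)cyclopentyl]-4-iodo-3-methylbut-3-en-1-yl 4-[(tert-butyldimethylsilyl)oxy]benzoate | COc1ccc(COC[C@]2(C)CC[C@](O)(C(C)C)[C@@H]2[C@H](OC(=O)c3ccc(O[Si](C)(C)C(C)(C)C)cc3)C/C(C)=C\I)cc1 | intermediate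
30 | (1R,3Z)-1-[(1S,2S,5R)-2-hydroxy-5-(hydroxymethyl)-5-methyl-2-(propan-2-yl)cyclopentyl]-4-iodo-3-methylbut-3-en-1-yl 4-[(tert-butyldimethylsilyl)oxy]benzoate | OC[C@]1(C)CC[C@](O)(C(C)C)[C@@H]1[C@H](OC(=O)c2ccc(O[Si](C)(C)C(C)(C)C)cc2)C/C(C)=C\I | intermediate
31 | (1R,3Z)-1-[(1S,2S,5R)-5-formyl-2-hydroxy-5-methyl-2-(propan-2-yl)cyclopentyl]-4-iodo-3-methylbut-3-en-1-yl 4-[(tert-butyldimethylsilyl)oxy]benzoate (cyclisation precursor) | O=C[C@]1(C)CC[C@](O)(C(C)C)[C@@H]1[C@H](OC(=O)c2ccc(O[Si](C)(C)C(C)(C)C)cc2)C/C(C)=C\I | intermediate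
32 | (Z)-alkenylchromium dichloride derived from 31, trivalent chromium on C9 (not isolated) | O=C[C@]1(C)CC[C@](O)(C(C)C)[C@@H]1[C@H](OC(=O)c2ccc(O[Si](C)(C)C(C)(C)C)cc2)C/C(C)=C\[Cr](Cl)Cl | intermediate
33 | (3S,3aS,4R,8S,8aR)-3,8-dihydroxy-6,8a-dimethyl-3-(propan-2-yl)-1,2,3,3a,4,5,8,8a-octahydroazulen-4-yl 4-[(tert-butyldimethylsilyl)oxy]benzoate (bicyclic C10 allylic alcohol) | CC1=C[C@H](O)[C@]2(C)CC[C@](O)(C(C)C)[C@@H]2[C@H](OC(=O)c3ccc(O[Si](C)(C)C(C)(C)C)cc3)C1 | intermediate
34 | (3S,3aS,4R,8S,8aR)-3-hydroxy-6,8a-dimethyl-8-[(3-methylbutanoyl)oxy]-3-(propan-2-yl)-1,2,3,3a,4,5,8,8a-octahydroazulen-4-yl 4-[(tert-butyldimethylsilyl)oxy]benzoate | CC1=C[C@H](OC(=O)CC(C)C)[C@]2(C)CC[C@](O)(C(C)C)[C@@H]2[C@H](OC(=O)c3ccc(O[Si](C)(C)C(C)(C)C)cc3)C1 | intermediate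
35 | (3S,3aS,4R,8S,8aR)-3-hydroxy-6,8a-dimethyl-8-[(3-methylbutanoyl)oxy]-3-(propan-2-yl)-1,2,3,3a,4,5,8,8a-octahydroazulen-4-yl 4-hydroxybenzoate (CNP0086724.3) | CC1=C[C@H](OC(=O)CC(C)C)[C@]2(C)CC[C@](O)(C(C)C)[C@@H]2[C@H](OC(=O)c2ccc(O)cc2)C1 | target

**Step count**

Total: 26 steps (22 in the main line, 2 for bromide 20, 2 for acid chloride 28).
Longest linear sequence: 22 steps (steps 1–13, 16–18 and 21–26, from 1 to 35).

**Steps most likely to fail, with fallbacks**

Step 24 (ring A closure). The addition to the C10 carbonyl may show poor facial selectivity, because the ring-controlled preference for the oxygen to turn away from the C1 methyl is only a model. The fallback sets the C10 centre by hydride addition instead of by the carbon–carbon bond formation. It sets out from 31: the cyclisation is run as above, and the alcohol of the wrong C10 configuration, the (8R)-epimer of 33, F1, is oxidised with Dess–Martin periodinane to the ring A enone (3S,3aS,4R,8aR)-3-hydroxy-6,8a-dimethyl-8-oxo-3-(propan-2-yl)-octahydroazulen-4-yl 4-[(tert-butyldimethylsilyl)oxy]benzoate F2. Luche reduction (NaBH4, CeCl3, MeOH, −78 °C) should then deliver hydride 1,2 from the exposed convex face of the cis-fused bicycle (the face of the C1 methyl and H-5) and so comes back to 33.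

Step 16 (dithiane alkylation). Lithiation of the dithiane on the very crowded C5 may be incomplete, or the hindered anion may react by electron transfer or elimination with the bromide instead of by substitution. The fallback replaces acyl-anion alkylation by addition to an aldehyde. It sets out from 16: hydrolysis of the dithiane (MeI, CaCO3, aqueous MeCN) gives (1R,2S,5R)-2-hydroxy-5-{[(4-methoxyphenyl)methoxy]methyl}-5-methyl-2-(propan-2-yl)cyclopentane-1-carbaldehyde F3. Barbier propargylation (propargyl bromide, zinc, THF–aqueous NH4Cl) gives the homopropargylic alcohol, the 2-(1-hydroxybut-3-yn-1-yl) analogue of 16, F4, as a mixture of C6 epimers. Zirconium-catalysed carboalumination (Me3Al, Cp2ZrCl2, 1,2-dichloroethane), chelation-controlled isomerisation of the alkenylalane by the neighbouring alkoxide on heating and iodinolysis (I2) give the (Z)-iodoalkene diol, the C6 epimer mixture of 24, F5. Dess–Martin oxidation of its secondary alcohol comes back to ketone 23, where step 18 sets C6.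

Step 9 (directed hydrogenation). The crowded, electron-poor tetrasubstituted alkene may be reduced slowly or incompletely by the iridium catalyst, or facial control may be lost if the acetal or ester oxygen binds the metal in place of the hydroxyl. The fallback reduces a fused butenolide instead, in which the lactone ring enforces cis ring fusion and later guarantees convex-face methylation. It sets out from 9: acid-catalysed methanolysis (p-TsOH, MeOH, reflux) closes the cis formyl ester to the pseudo-ester (4S)-4-hydroxy-3-methoxy-4-(propan-2-yl)-3,4,5,6-tetrahydro-1H-cyclopenta[c]furan-1-one F6 (acetal epimers). Heterogeneous hydrogenation (H2, Rh/Al2O3, EtOAc), syn to the hydroxyl and anti to isopropyl, gives the cis-fused lactone with H-3a, H-6a and the 4-hydroxyl on one face, F7. Methylation (LiN(iPr)2, 2.3 equiv; MeI) on the convex face gives the 6a-methyl lactone F8. Propane-1,3-dithiol with BF3·OEt2 opens the pseudo-ester to (1R,2R,3S)-2-(1,3-dithian-2-yl)-3-hydroxy-1-methyl-3-(propan-2-yl)cyclopentane-1-carboxylic acid F9, and LiAlH4 reduction comes back to 15.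

Further compounds
F1 | step 24 | (3S,3aS,4R,8R,8aR)-3,8-dihydroxy-6,8a-dimethyl-3-(propan-2-yl)-1,2,3,3a,4,5,8,8a-octahydroazulen-4-yl 4-[(tert-butyldimethylsilyl)oxy]benzoate (C10 epimer of 33) | CC1=C[C@@H](O)[C@]2(C)CC[C@](O)(C(C)C)[C@@H]2[C@H](OC(=O)c3ccc(O[Si](C)(C)C(C)(C)C)cc3)C1
F2 | step 24 | (3S,3aS,4R,8aR)-3-hydroxy-6,8a-dimethyl-8-oxo-3-(propan-2-yl)-1,2,3,3a,4,5,8,8a-octahydroazulen-4-yl 4-[(tert-butyldimethylsilyl)oxy]benzoate | CC1=CC(=O)[C@]2(C)CC[C@](O)(C(C)C)[C@@H]2[C@H](OC(=O)c3ccc(O[Si](C)(C)C(C)(C)C)cc3)C1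
F3 | step 16 | (1R,2S,5R)-2-hydroxy-5-{[(4-methoxyphenyl)methoxy]methyl}-5-methyl-2-(propan-2-yl)cyclopentane-1-carbaldehyde | COc1ccc(COC[C@]2(C)CC[C@](O)(C(C)C)[C@@H]2C=O)cc1
F4 | step 16 | (1S,2S,3R)-2-(1-hydroxybut-3-yn-1-yl)-3-{[(4-methoxyphenyl)methoxy]methyl}-3-methyl-1-(propan-2-yl)cyclopentan-1-ol (epimers at the carbinol carbon C6) | COc1ccc(COC[C@]2(C)CC[C@](O)(C(C)C)[C@@H]2C(O)CC#C)cc1
F5 | step 16 | (1S,2S,3R)-2-[(3Z)-1-hydroxy-4-iodo-3-methylbut-3-en-1-yl]-3-{[(4-methoxyphenyl)methoxy]methyl}-3-methyl-1-(propan-2-yl)cyclopentan-1-ol (epimers at C6) | COc1ccc(COC[C@]2(C)CC[C@](O)(C(C)C)[C@@H]2C(O)C/C(C)=C\I)cc1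
F6 | step 9 | (4S)-4-hydroxy-3-methoxy-4-(propan-2-yl)-3,4,5,6-tetrahydro-1H-cyclopenta[c]furan-1-one (acetal epimers) | COC1OC(=O)C2=C1[C@@](O)(C(C)C)CC2
F7 | step 9 | cis-fused (4S)-4-hydroxy-3-methoxy-4-(propan-2-yl)hexahydro-1H-cyclopenta[c]furan-1-one, H-3a, H-6a and 4-OH on one face (acetal epimers) | COC1OC(=O)[C@@H]2CC[C@](O)(C(C)C)[C@H]12
F8 | step 9 | cis-fused (4S)-4-hydroxy-3-methoxy-6a-methyl-4-(propan-2-yl)hexahydro-1H-cyclopenta[c]furan-1-one, 6a-methyl, H-3a and 4-OH on one face (acetal epimers) | COC1OC(=O)[C@]2(C)CC[C@](O)(C(C)C)[C@H]12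
F9 | step 9 | (1R,2R,3S)-2-(1,3-dithian-2-yl)-3-hydroxy-1-methyl-3-(propan-2-yl)cyclopentane-1-carboxylic acid | OC(=O)[C@]1(C)CC[C@](O)(C(C)C)[C@@H]1C2SCCCS2
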